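**Retrosynthetic overview**
1. Target ⇐ its penta-O-benzyl ether by hydrogenolysis (no stereocentre touched).
2. Penta-O-benzyl ether ⇐ one flask, from an aryl glycidyl-type ether and a 2-hydroxychalcone: 6-endo Friedel–Crafts epoxy-arene closure makes the lower pyran ring (C4–C4a); the same D ring then attacks C4 of the flavylium ion formed by cyclodehydration of the chalcone (upper pyran ring, C4–C8); ionic hydrogenation fixes 2,4-cis.
3. Epoxy ether ⇐ Mitsunobu inversion of an erythro epoxy alcohol with 3,5-bis(benzyloxy)phenol ⇐ Sharpless kinetic resolution of an aryl vinyl carbinol ⇐ aldehyde + vinyl Grignard.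
4. Chalcone ⇐ Claisen–Schmidt condensation of two benzylated catalogue arenes.
5. Ring order: lower pyran ring, then upper pyran ring, in the same operation; all five benzene rings are bought.

Assumption: the sense of induction of the chiral acid at C4 in step 5 is taken as shown; if a trial run gives the 4R epimer, the antipodal catalyst is used.

**Step 1**
Reactants: 1 4-(benzyloxy)benzaldehyde
Product: 2 rac-1-[4-(benzyloxy)phenyl]prop-2-en-1-ol
Conditions: vinylMgBr (1.2 equiv), THF, −78 → 0 °C; then H2O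
Reagents that add atoms: vinylmagnesium bromide, C=C[Mg]Br
Why: Grignard 1,2-addition to an aryl aldehyde; the racemate is resolved in step 2.

**Step 2**
Reactants: 2 rac-1-[4-(benzyloxy)phenyl]prop-2-en-1-ol
Product: 3 (S)-[4-(benzyloxy)phenyl][(2R)-oxiran-2-yl]methanol
Conditions: Ti(OiPr)4 (0.2 equiv), L-(+)-DIPT (0.25 equiv), t-BuOOH (0.6 equiv), 4 Å MS, CH2Cl2, −20 °C, stopped at ca. 55% conversion (unreacted (S)-2 removed by chromatography)
Reagents that add atoms: tert-butyl hydroperoxide, CC(C)(C)OO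
Why: Sharpless kinetic resolution of a secondary allylic alcohol: with L-(+)-tartrate the (R)-carbinol is epoxidised fast and erythro-selectively, which sets both the carbinol (S) and the oxirane (R) centres.

**Step 3**
Reactants: 3 (S)-[4-(benzyloxy)phenyl][(2R)-oxiran-2-yl]methanol; 4 3,5-bis(benzyloxy)phenol
Product: 5 (2R)-2-[(R)-[4-(benzyloxy)phenyl][3,5-bis(benzyloxy)phenoxy]methyl]oxirane
Conditions: PPh3, DIAD, toluene, 0 °C → rt
Reagents that add atoms: none
Why: Mitsunobu etherification with SN2 inversion at the benzylic carbinol (S → R, erythro → threo, the relative configuration of a 2,3-cis flavan-3-ol); the neighbouring epoxide disfavours benzylic ionisation and its own stereocentre is untouched.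

**Step 4**
Reactants: 6 4-(benzyloxy)-2-hydroxybenzaldehyde; 7 1-[4-(benzyloxy)phenyl]ethan-1-one
Product: 8 (E)-3-[4-(benzyloxy)-2-hydroxyphenyl]-1-[4-(benzyloxy)phenyl]prop-2-en-1-one
Conditions: KOH (3 equiv), EtOH, rt; then dil. HCl
Reagents that add atoms: none
Why: Claisen–Schmidt aldol condensation, the classical route to (E)-2-hydroxychalcones; no stereocentre is formed.

**Step 5**
Reactants: 5 (2R)-2-[(R)-[4-(benzyloxy)phenyl][3,5-bis(benzyloxy)phenoxy]methyl]oxirane; 8 (E)-3-[4-(benzyloxy)-2-hydroxyphenyl]-1-[4-(benzyloxy)phenyl]prop-2-en-1-one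
Product: 12 (2R,3R)-5,7-bis(benzyloxy)-8-[(2S,4S)-7-(benzyloxy)-2-(4-benzyloxyphenyl)chroman-4-yl]-2-(4-benzyloxyphenyl)chroman-3-ol, via tri-O-benzyl-epiafzelechin 9 (not isolated), via flavylium ion 10 (not isolated), via 4-aryl-flav-2-ene 11 (not isolated)
Conditions: (R)-TRIP N-triflylphosphoramide (10 mol%), 4 Å MS, CH2Cl2, 0 °C → rt (5 consumed); then 8 (1.2 equiv), −20 °C → rt; then Et3SiH (3 equiv), TFA (5 equiv), −40 °C; aq. NaHCO3
Reagents that add atoms: none
Why: Proposed new method: one strong chiral Brønsted acid drives two consecutive Friedel–Crafts events of the same phloroglucinol-type ring — protonation of the terminal epoxide of 5 triggers 6-endo attack of the ortho carbon on the CH2 terminus (the C2–O and C3–O bonds are untouched, so 2R,3R-cis is carried over; closest known type: Au(III)- or HFIP-promoted epoxy-arene cyclisation of aryl glycidyl ethers to chroman-3-ols), then the acid turns 2-hydroxychalcone 8 by E/Z isomerisation and cyclodehydration into flavylium ion 10 paired with the chiral phosphoramidate, and C8 of 9 (the position attacked by electrophiles in 5,7-di-O-benzyl flavan-3-ols) adds to C4 on the face left open by the anion, which is hydrogen-bonded to the 3-OH, setting 4S (closest known type: counter-anion-directed additions to benzopyrylium ions and phosphoric-acid-catalysed Friedel–Crafts/cyclodehydration of 2-hydroxychalcones to 4-aryl-4H-chromenes); finally TFA protonates enol ether 11 at C3 and Et3SiH delivers hydride to C2 of the oxocarbenium ion anti to the C4 aryl group, giving the 2,4-cis (2S,4S) flavan (ionic hydrogenation, as in lactol reductions to cis-2,4-disubstituted chromans); any 4R epimer is removed by chromatography.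

**Step 6**
Reactants: 12 (2R,3R)-5,7-bis(benzyloxy)-8-[(2S,4S)-7-(benzyloxy)-2-(4-benzyloxyphenyl)chroman-4-yl]-2-(4-benzyloxyphenyl)chroman-3-ol
Product: 13 (2R,3R)-8-[(2S,4S)-7-hydroxy-2-(4-hydroxyphenyl)chroman-4-yl]-2-(4-hydroxyphenyl)chroman-3,5,7-triol
Conditions: H2 (1 atm), Pd(OH)2/C, THF–MeOH, rt
Reagents that add atoms: none
Why: Hydrogenolysis of the five aryl benzyl ethers under neutral conditions, as used for benzylated proanthocyanidins; the interflavan bond and all four stereocentres are untouched.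

**Compound list**
1 | 4-(benzyloxy)benzaldehyde | O=Cc1ccc(OCc2ccccc2)cc1 | starting material
2 | rac-1-[4-(benzyloxy)phenyl]prop-2-en-1-ol | C=CC(O)c1ccc(OCc2ccccc2)cc1 | intermediate
3 | (S)-[4-(benzyloxy)phenyl][(2R)-oxiran-2-yl]methanol | O[C@H]([C@H]1CO1)c1ccc(OCc2ccccc2)cc1 | intermediate
4 | 3,5-bis(benzyloxy)phenol | Oc1cc(OCc2ccccc2)cc(OCc2ccccc2)c1 | starting material
5 | (2R)-2-[(R)-[4-(benzyloxy)phenyl][3,5-bis(benzyloxy)phenoxy]methyl]oxirane | O(c1cc(OCc2ccccc2)cc(OCc2ccccc2)c1)[C@@H]([C@H]1CO1)c1ccc(OCc2ccccc2)cc1 | intermediate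
6 | 4-(benzyloxy)-2-hydroxybenzaldehyde | O=Cc1ccc(OCc2ccccc2)cc1O | starting material
7 | 1-[4-(benzyloxy)phenyl]ethan-1-one | CC(=O)c1ccc(OCc2ccccc2)cc1 | starting material
8 | (E)-3-[4-(benzyloxy)-2-hydroxyphenyl]-1-[4-(benzyloxy)phenyl]prop-2-en-1-one | O=C(/C=C/c1ccc(OCc2ccccc2)cc1O)c1ccc(OCc2ccccc2)cc1 | intermediate
9 | (2R,3R)-5,7-bis(benzyloxy)-2-[4-(benzyloxy)phenyl]chroman-3-ol (5,7,4'-tri-O-benzyl-epiafzelechin) | O[C@@H]1Cc2c(OCc3ccccc3)cc(OCc3ccccc3)cc2O[C@@H]1c1ccc(OCc2ccccc2)cc1 | intermediate (not isolated)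
10 | 7-(benzyloxy)-2-[4-(benzyloxy)phenyl]chromenylium ion (paired with the catalyst anion) | c1(-c2ccc(OCc3ccccc3)cc2)ccc2ccc(OCc3ccccc3)cc2[o+]1 | intermediate (not isolated)
11 | (2R,3R)-5,7-bis(benzyloxy)-8-[(4S)-7-(benzyloxy)-2-(4-benzyloxyphenyl)-4H-chromen-4-yl]-2-(4-benzyloxyphenyl)chroman-3-ol | C(c1ccccc1)Oc1ccc(C2=C[C@H](c3c(OCc5ccccc5)cc(OCc5ccccc5)c4c3O[C@H](c3ccc(OCc5ccccc5)cc3)[C@H](O)C4)c3ccc(OCc5ccccc5)cc3O2)cc1 | intermediate (not isolated)
12 | (2R,3R)-5,7-bis(benzyloxy)-8-[(2S,4S)-7-(benzyloxy)-2-(4-benzyloxyphenyl)chroman-4-yl]-2-(4-benzyloxyphenyl)chroman-3-ol | C(c1ccccc1)Oc1ccc([C@@H]2C[C@H](c3c(OCc5ccccc5)cc(OCc5ccccc5)c4c3O[C@H](c3ccc(OCc5ccccc5)cc3)[C@H](O)C4)c3ccc(OCc5ccccc5)cc3O2)cc1 | intermediate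
13 | (2R,3R)-8-[(2S,4S)-7-hydroxy-2-(4-hydroxyphenyl)chroman-4-yl]-2-(4-hydroxyphenyl)chroman-3,5,7-triol | Oc1ccc([C@@H]2C[C@H](c3c(O)cc(O)c4c3O[C@H](c3ccc(O)cc3)[C@H](O)C4)c3ccc(O)cc3O2)cc1 | target

**Total step count:** 6
**Longest linear sequence:** 5 (steps 1, 2, 3, 5, 6)

**Three steps most likely to fail**

Step 5 (three acid-driven stages in one flask; C8 versus C6 attack; catalyst control at C4 against a chiral nucleophile). The fallback sets out from 5 and 6 and comes back at 12; it makes the two rings in separate operations of a different kind. Compound 5 is cyclised with AuCl3/AgOTf and 9 is isolated. NBS then brominates 9 at C8 to give (2R,3R)-5,7-bis(benzyloxy)-2-(4-benzyloxyphenyl)-8-bromochroman-3-ol F1. Aldehyde 6 is treated with Boc2O/DMAP to give tert-butyl [5-(benzyloxy)-2-formylphenyl] carbonate F2. F1 is deprotonated with i-PrMgCl, lithiated with t-BuLi at −78 °C and added to F2 in the presence of bought 4-(benzyloxy)styrene and MgBr2·OEt2. Boc migration to the benzylic alkoxide and elimination generate the A-ring ortho-quinone methide, which takes up the styrene in an endo inverse-demand hetero-Diels–Alder reaction. This gives the 2,4-cis flavan 12 directly; the two C4 epimers are separated by chromatography.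

Step 3 (a p-alkoxybenzylic alcohol may react partly by SN1 under Mitsunobu conditions and lose configuration). The fallback sets out from 1 and 4 and comes back at 5; the aryl ether is made by epoxide opening instead of carbinol displacement. Ando olefination of 1 gives ethyl (Z)-3-(4-benzyloxyphenyl)prop-2-enoate F3. DIBAL reduction gives (Z)-3-(4-benzyloxyphenyl)prop-2-en-1-ol F4. Sharpless epoxidation with D-(−)-DIPT gives [(2R,3S)-3-(4-benzyloxyphenyl)oxiran-2-yl]methanol F5. Ti(OiPr)4-mediated C3-selective opening by phenol 4, with inversion at the benzylic carbon, gives (2R,3R)-3-(4-benzyloxyphenyl)-3-[3,5-bis(benzyloxy)phenoxy]propane-1,2-diol F6. Cyclodehydration through the activated primary hydroxyl (PPh3, DIAD) closes the terminal epoxide with retention at C2 and gives 5.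

Step 2 (slow epoxidation of a terminal alkene, Lewis-acid sensitivity of the p-alkoxybenzylic epoxy alcohol, 50% ceiling). The fallback sets out from 1 and comes back at 3; the absolute configuration comes from C–C bond formation instead of resolution. Catalytic asymmetric vinylation of 1 with divinylzinc and (+)-MIB gives (R)-1-(4-benzyloxyphenyl)prop-2-en-1-ol F7. This is then epoxidised to full conversion in the matched, erythro-selective hydroxyl-directed sense (Ti(OiPr)4/L-(+)-DIPT/t-BuOOH, or VO(acac)2/t-BuOOH) to give 3.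

**Further compounds**
F1 | step 5 | (2R,3R)-5,7-bis(benzyloxy)-2-(4-benzyloxyphenyl)-8-bromochroman-3-ol | O[C@@H]1Cc2c(OCc3ccccc3)cc(OCc3ccccc3)c(Br)c2O[C@@H]1c1ccc(OCc2ccccc2)cc1
F2 | step 5 | tert-butyl [5-(benzyloxy)-2-formylphenyl] carbonate | CC(C)(C)OC(=O)Oc1cc(OCc2ccccc2)ccc1C=O
F3 | step 3 | ethyl (Z)-3-(4-benzyloxyphenyl)prop-2-enoate | CCOC(=O)/C=C\c1ccc(OCc2ccccc2)cc1
F4 | step 3 | (Z)-3-(4-benzyloxyphenyl)prop-2-en-1-ol | OC/C=C\c1ccc(OCc2ccccc2)cc1
F5 | step 3 | [(2R,3S)-3-(4-benzyloxyphenyl)oxiran-2-yl]methanol | OC[C@H]1O[C@H]1c1ccc(OCc2ccccc2)cc1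
F6 | step 3 | (2R,3R)-3-(4-benzyloxyphenyl)-3-[3,5-bis(benzyloxy)phenoxy]propane-1,2-diol | OC[C@@H](O)[C@H](Oc1cc(OCc2ccccc2)cc(OCc2ccccc2)c1)c1ccc(OCc2ccccc2)cc1
F7 | step 2 | (R)-1-(4-benzyloxyphenyl)prop-2-en-1-ol | C=C[C@@H](O)c1ccc(OCc2ccccc2)cc1
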